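**Retrosynthetic overview** (ring atoms: C1 carbonyl, C2 allyl-bearing, C3 vinyl CH, C4 quaternary C–OMe, C5 enol-ether carbon, C6 vinyl CH; side chain C8 = CHMe on C4, C7 = ArCH2)
1. Feature: in the cyclohexa-2,5-dienone ring, C4 (quaternary C–O) and C5 (C–OMe at carbonyl oxidation level) are adjacent, both carbonyl-derived and of like polarity. C4–C5 is therefore cut as an acyl-anion addition (C5 aldehyde onto C4 ketone), a carbene-catalysed crossed benzoin that closes the six-membered ring in one ring-forming event.
2. The acyclic keto-aldehyde 13 (C1 stored as a dioxolane) comes from a C3–C4 Weinreb ketone synthesis (amide 5 plus the Grignard reagent of bromo ketal 9) and ozonolysis; C8 is set by Evans alkylation.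
3. After ring closure: C4–OH is methylated, C1 is unmasked to the 1,3-dione, the C5 enol ether is placed by a silyl-relay O-methylation, and C2 is functionalised through its α′-enolate (hydroxylation, diosphenol triflate), which puts C2=C3 in place before a final Stille allylation.

Key step: step 7

Assumption: the (5aS,10bR) antipode of the aminoindanol-derived triazolium salt is taken as the one that gives the (R)-carbinol of 14; if a pilot run shows the opposite sense, the mirror-image salt is used.

**Step 1**
Reactants: 1 (4R)-4-benzyl-3-propanoyl-1,3-oxazolidin-2-one; 2 3,4-dimethoxybenzyl bromide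
Product: 4 (4R)-4-benzyl-3-[(2S)-3-(3,4-dimethoxyphenyl)-2-methylpropanoyl]-1,3-oxazolidin-2-one, via sodium enolate 3 (not isolated)
Conditions: NaN(SiMe3)2, THF, −78 °C; then 2, −78 to −20 °C
Reagents that add atoms: none
Why: Evans asymmetric alkylation, in which the chelated (Z)-enolate is attacked by the benzylic bromide on the face away from the benzyl group of the (R)-auxiliary, so that the side-chain centre (C8 of the target) should be set as S and any minor diastereomer removed by chromatography.

**Step 2**
Reactants: 4
Product: 5 (2S)-3-(3,4-dimethoxyphenyl)-N-methoxy-N,2-dimethylpropanamide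
Conditions: MeNH(OMe)·HCl, AlMe3, CH2Cl2, −10 °C to rt; 1 M HCl work-up
Reagents that add atoms: N,O-dimethylhydroxylamine hydrochloride, CNOC.Cl
Why: Aluminium-amide transamination of an N-acyl oxazolidinone (Weinreb amide formation), which attacks the exocyclic imide carbonyl under Lewis-acidic, non-enolising conditions, so C8 should be retained and the auxiliary released.

**Step 3**
Reactants: 6 3-bromopropanoyl chloride; 7 allyltrimethylsilane
Product: 8 1-bromohex-5-en-3-one
Conditions: AlCl3, CH2Cl2, −78 °C
Reagents that add atoms: none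
Why: Lewis-acid-promoted acylation of an allylsilane (Sakurai-type), in which the activated acid chloride is attacked by the γ-carbon of the silane and chlorotrimethylsilane is lost, giving the β,γ-unsaturated ketone, which is kept cold and used at once.

**Step 4**
Reactants: 8
Product: 9 2-(2-bromoethyl)-2-(prop-2-en-1-yl)-1,3-dioxolane
Conditions: (Me3SiOCH2)2, Me3SiOTf (5 mol%), CH2Cl2, −78 to −20 °C; pyridine quench
Reagents that add atoms: 1,2-bis(trimethylsilyloxy)ethane, C[Si](C)(C)OCCO[Si](C)(C)C
Why: Noyori ketalisation, a cold, non-aqueous silyl-triflate-catalysed exchange that should neither eliminate HBr from the β-bromo ketone nor move the β,γ-double bond into conjugation.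

**Step 5**
Reactants: 9; 5
Product: 11 (2S)-1-(3,4-dimethoxyphenyl)-2-methyl-5-[2-(prop-2-en-1-yl)-1,3-dioxolan-2-yl]pentan-3-one, via Grignard reagent 10 (not isolated)
Conditions: Mg turnings, THF, 25–30 °C; then 5, THF, 0 °C; aqueous NH4Cl work-up
Reagents that add atoms: none
Why: Weinreb ketone synthesis, in which the primary alkylmagnesium bromide (formed below 30 °C, where 2-dioxolanylethyl Grignard reagents are stable) adds once to the N-methoxy-N-methylamide and the chelated adduct resists both a second addition and enolisation, so the C3–C4 bond is made with C8 intact.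

**Step 6**
Reactants: 11
Product: 13 2-{2-[(4S)-5-(3,4-dimethoxyphenyl)-4-methyl-3-oxopentyl]-1,3-dioxolan-2-yl}acetaldehyde, via ozonide 12 (not isolated)
Conditions: O3, CH2Cl2, −78 °C, Sudan Red 7B end-point; PPh3, −78 °C to rt
Reagents that add atoms: ozone, [O-][O+]=O
Why: Ozonolysis with reductive work-up, in which the terminal alkene reacts far faster than the dimethoxyarene (the dye end-point stops the gas flow) while ketal and ketone are inert; the sensitive β-ketal aldehyde is used directly.

**Step 7**
Reactants: 13
Product: 14 (8R)-8-[(2S)-1-(3,4-dimethoxyphenyl)propan-2-yl]-8-hydroxy-1,4-dioxaspiro[4.5]decan-7-one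
Conditions: (5aS,10bR)-2-(pentafluorophenyl)-5a,10b-dihydro-4H,6H-indeno[2,1-b][1,2,4]triazolo[4,3-d][1,4]oxazin-2-ium tetrafluoroborate (20 mol%), Et3N (20 mol%), toluene (0.02 M), rt
Reagents that add atoms: none
Why: The carbene from the triazolium salt adds to the C5 aldehyde, proton transfer gives the enaminol (Breslow intermediate), this acyl-anion equivalent attacks the C4 ketone, and proton transfer with loss of the carbene releases the α-ketol. The closest known reaction type is the enantioselective intramolecular crossed aldehyde–ketone benzoin cyclisation with chiral bicyclic triazolium salts to six-membered tertiary α-ketols. The ring closes in the 6-exo-trig mode through a chair-like transition state in which the enaminol O–H is hydrogen-bonded to the ketone oxygen. The new C4 centre is set by the catalyst, whose indane wall shields one face of the enaminol so that the ketone presents the face leading to the (R)-carbinol, whereas C8 (methyl against arylmethyl) exerts little bias; any C4 epimer is a diastereomer and is removed by chromatography. The step needs donor/acceptor chemoselectivity and cyclisation over dimerisation, which are secured because only the aldehyde can form the enaminol, the ketone is the one internal electrophile at six-ring distance, the ketal carbon gives a gem-disubstituent effect and the solution is dilute. Only catalytic amine base is present, so that enolisation (C8 epimerisation, β-elimination of a ketal oxygen) should stay slow relative to carbene catalysis.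

**Step 8**
Reactants: 14
Product: 15 (8R)-8-[(2S)-1-(3,4-dimethoxyphenyl)propan-2-yl]-8-methoxy-1,4-dioxaspiro[4.5]decan-7-one
Conditions: MeOTf (5 equiv), 2,6-di-tert-butyl-4-methylpyridine (6 equiv), CH2Cl2, rt to 40 °C
Reagents that add atoms: methyl trifluoromethanesulfonate, COS(=O)(=O)C(F)(F)F
Why: O-Methylation of a hindered alcohol with methyl triflate and a non-nucleophilic pyridine, chosen because these non-basic conditions cannot enolise the ketone toward C6 (which would expel a ketal oxygen) or trigger retro-benzoin, and the ketal oxygens are much poorer nucleophiles than the hydroxyl.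

**Step 9**
Reactants: 15
Product: 16 (4R)-4-[(2S)-1-(3,4-dimethoxyphenyl)propan-2-yl]-4-methoxycyclohexane-1,3-dione
Conditions: 1 M HCl, THF, rt
Reagents that add atoms: water, O
Why: Acid hydrolysis of a ketal, in which every side path (β-elimination to a vinylogous ester) converges on the same 1,3-dione; C5 is kept at the carbonyl level so that its enol ether can be made by O-alkylation, not by dehydrogenating a β-methoxy ketone that would tend to lose methanol.

**Step 10**
Reactants: 16
Product: 18 (4R)-4-[(2S)-1-(3,4-dimethoxyphenyl)propan-2-yl]-3,4-dimethoxycyclohex-2-en-1-one, via triisopropylsilyl enol ether 17 (not isolated)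
Conditions: i-Pr3SiOTf (1.05 equiv), 2,6-di-tert-butyl-4-methylpyridine (2.5 equiv), CH2Cl2, −78 to 0 °C; then MeOTf (1.5 equiv), 0 °C to rt; aqueous NaHCO3
Reagents that add atoms: methyl trifluoromethanesulfonate, COS(=O)(=O)C(F)(F)F
Why: Proposed new method: the bulky silyl group should go on the unhindered enol oxygen at C1 (direct etherification of 4,4-disubstituted cyclohexane-1,3-diones is known to favour this distal oxygen, which is the wrong one for the target), leaving the C5 carbonyl oxygen of the vinylogous silyl ester as the only nucleophilic site for methyl triflate. Methylation there gives a 1-silyloxy-3-methoxyallyl cation that loses the silyl group to triflate (or to water on work-up), so the methyl ends on the C5 oxygen and the carbonyl at C1. The closest known reaction types are the O-alkylation of vinylogous esters and amides at the carbonyl oxygen by methyl triflate or trialkyloxonium salts, and the alkylation of silyl esters with loss of silicon.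

**Step 11**
Reactants: 18
Product: 20 (4R)-4-[(2S)-1-(3,4-dimethoxyphenyl)propan-2-yl]-6-hydroxy-3,4-dimethoxycyclohex-2-en-1-one, via potassium enolate 19 (not isolated)
Conditions: KN(SiMe3)2, THF, −78 °C; 2-(phenylsulfonyl)-3-phenyloxaziridine, −78 °C; AcOH quench
Reagents that add atoms: 2-(phenylsulfonyl)-3-phenyloxaziridine, O=S(=O)(N1OC1c1ccccc1)c1ccccc1
Why: Davis oxidation of the kinetic α′-enolate, regiospecific because C2–H is the only acidic position of the vinylogous ester (C4 is quaternary, C6 vinylic), which avoids a late electrophilic halogenation that the electron-rich C6 of the finished dienone would contest; the C2 configuration is irrelevant.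

**Step 12**
Reactants: 20
Product: 22 (4S)-4-[(2S)-1-(3,4-dimethoxyphenyl)propan-2-yl]-2-hydroxy-4,5-dimethoxycyclohexa-2,5-dien-1-one, via 1,2-diketone 21 (not isolated)
Conditions: Dess–Martin periodinane (1.2 equiv), CH2Cl2, rt
Reagents that add atoms: none
Why: Dess–Martin oxidation of the α-hydroxy ketone to the 1,2-diketone, which can enolise only toward C3 and so should give the diosphenol with the C2=C3 double bond in place, aromatisation being blocked by the quaternary C4.

**Step 13**
Reactants: 22
Product: 23 (3S)-3-[(2S)-1-(3,4-dimethoxyphenyl)propan-2-yl]-3,4-dimethoxy-6-oxocyclohexa-1,4-dien-1-yl trifluoromethanesulfonate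
Conditions: PhNTf2, Et3N, DMAP (cat.), CH2Cl2, 0 °C to rt
Reagents that add atoms: N-phenylbis(trifluoromethanesulfonimide), O=S(=O)(N(c1ccccc1)S(=O)(=O)C(F)(F)F)C(F)(F)F
Why: O-Triflation of the acidic diosphenol hydroxyl with a mild triflimide reagent, which fixes a cross-coupling handle on C2 and nowhere else.

**Step 14**
Reactants: 23; 24 allyltributylstannane
Product: 25 (4S)-4-[(2S)-1-(3,4-dimethoxyphenyl)propan-2-yl]-4,5-dimethoxy-2-(prop-2-en-1-yl)cyclohexa-2,5-dien-1-one
Conditions: Pd(PPh3)4 (5 mol%), LiCl (3 equiv), THF, 65 °C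
Reagents that add atoms: none
Why: Stille coupling, in which zerovalent palladium inserts into the electron-poor vinyl triflate, the allyl group is transferred from tin with chloride assistance and reductive elimination forms C2–allyl under neutral conditions that should leave the dienone, the enol ether, both stereocentres and the position of the allyl double bond untouched.

**Compound list**
1 | (4R)-4-benzyl-3-propanoyl-1,3-oxazolidin-2-one | CCC(=O)N1[C@H](Cc2ccccc2)COC1=O | starting material
2 | 3,4-dimethoxybenzyl bromide | COc1ccc(CBr)cc1OC | starting material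
3 | sodium (Z)-enolate of 1 | [Na+].C/C=C(\[O-])N1[C@H](Cc2ccccc2)COC1=O | intermediate (not isolated)
4 | (4R)-4-benzyl-3-[(2S)-3-(3,4-dimethoxyphenyl)-2-methylpropanoyl]-1,3-oxazolidin-2-one | O=C([C@@H](C)Cc1ccc(OC)c(OC)c1)N1[C@H](Cc2ccccc2)COC1=O | intermediate
5 | (2S)-3-(3,4-dimethoxyphenyl)-N-methoxy-N,2-dimethylpropanamide | CON(C)C(=O)[C@@H](C)Cc1ccc(OC)c(OC)c1 | intermediate
6 | 3-bromopropanoyl chloride | O=C(Cl)CCBr | starting material
7 | allyltrimethylsilane | C=CC[Si](C)(C)C | starting material
8 | 1-bromohex-5-en-3-one | C=CCC(=O)CCBr | intermediate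
9 | 2-(2-bromoethyl)-2-(prop-2-en-1-yl)-1,3-dioxolane | C=CCC1(CCBr)OCCO1 | intermediate
10 | {2-[2-(prop-2-en-1-yl)-1,3-dioxolan-2-yl]ethyl}magnesium bromide | C=CCC1(CC[Mg]Br)OCCO1 | intermediate (not isolated)
11 | (2S)-1-(3,4-dimethoxyphenyl)-2-methyl-5-[2-(prop-2-en-1-yl)-1,3-dioxolan-2-yl]pentan-3-one | C=CCC1(CCC(=O)[C@@H](C)Cc2ccc(OC)c(OC)c2)OCCO1 | intermediate
12 | ozonide (1,2,4-trioxolane) of 11 | C1OC(CC2(CCC(=O)[C@@H](C)Cc3ccc(OC)c(OC)c3)OCCO2)OO1 | intermediate (not isolated)
13 | 2-{2-[(4S)-5-(3,4-dimethoxyphenyl)-4-methyl-3-oxopentyl]-1,3-dioxolan-2-yl}acetaldehyde | O=CCC1(CCC(=O)[C@@H](C)Cc2ccc(OC)c(OC)c2)OCCO1 | intermediate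
14 | (8R)-8-[(2S)-1-(3,4-dimethoxyphenyl)propan-2-yl]-8-hydroxy-1,4-dioxaspiro[4.5]decan-7-one | C1C[C@@](O)([C@@H](C)Cc2ccc(OC)c(OC)c2)C(=O)CC13OCCO3 | intermediate
15 | (8R)-8-[(2S)-1-(3,4-dimethoxyphenyl)propan-2-yl]-8-methoxy-1,4-dioxaspiro[4.5]decan-7-one | C1C[C@@](OC)([C@@H](C)Cc2ccc(OC)c(OC)c2)C(=O)CC13OCCO3 | intermediate
16 | (4R)-4-[(2S)-1-(3,4-dimethoxyphenyl)propan-2-yl]-4-methoxycyclohexane-1,3-dione | C1C[C@@](OC)([C@@H](C)Cc2ccc(OC)c(OC)c2)C(=O)CC1=O | intermediate
17 | (6R)-6-[(2S)-1-(3,4-dimethoxyphenyl)propan-2-yl]-6-methoxy-3-[(triisopropylsilyl)oxy]cyclohex-2-en-1-one | C1C[C@@](OC)([C@@H](C)Cc2ccc(OC)c(OC)c2)C(=O)C=C1O[Si](C(C)C)(C(C)C)C(C)C | intermediate (not isolated)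
18 | (4R)-4-[(2S)-1-(3,4-dimethoxyphenyl)propan-2-yl]-3,4-dimethoxycyclohex-2-en-1-one | O=C1CC[C@@](OC)([C@@H](C)Cc2ccc(OC)c(OC)c2)C(OC)=C1 | intermediate
19 | potassium cross-conjugated dienolate of 18 | [K+].[O-]C1=CC[C@@](OC)([C@@H](C)Cc2ccc(OC)c(OC)c2)C(OC)=C1 | intermediate (not isolated)
20 | (4R)-4-[(2S)-1-(3,4-dimethoxyphenyl)propan-2-yl]-6-hydroxy-3,4-dimethoxycyclohex-2-en-1-one (C6 epimers) | O=C1C(O)C[C@@](OC)([C@@H](C)Cc2ccc(OC)c(OC)c2)C(OC)=C1 | intermediate
21 | (5R)-5-[(2S)-1-(3,4-dimethoxyphenyl)propan-2-yl]-4,5-dimethoxycyclohex-3-ene-1,2-dione | O=C1C(=O)C[C@@](OC)([C@@H](C)Cc2ccc(OC)c(OC)c2)C(OC)=C1 | intermediate (not isolated)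
22 | (4S)-4-[(2S)-1-(3,4-dimethoxyphenyl)propan-2-yl]-2-hydroxy-4,5-dimethoxycyclohexa-2,5-dien-1-one | O=C1C(O)=C[C@@](OC)([C@@H](C)Cc2ccc(OC)c(OC)c2)C(OC)=C1 | intermediate
23 | (3S)-3-[(2S)-1-(3,4-dimethoxyphenyl)propan-2-yl]-3,4-dimethoxy-6-oxocyclohexa-1,4-dien-1-yl trifluoromethanesulfonate | O=C1C(OS(=O)(=O)C(F)(F)F)=C[C@@](OC)([C@@H](C)Cc2ccc(OC)c(OC)c2)C(OC)=C1 | intermediate
24 | allyltributylstannane | C=CC[Sn](CCCC)(CCCC)CCCC | starting material
25 | (4S)-4-[(2S)-1-(3,4-dimethoxyphenyl)propan-2-yl]-4,5-dimethoxy-2-(prop-2-en-1-yl)cyclohexa-2,5-dien-1-one | C=CCC1=C[C@@](OC)([C@@H](C)Cc2ccc(OC)c(OC)c2)C(OC)=CC1=O | target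

**Step count**
Total: 14 steps. Longest linear sequence: 12 steps (1, 2, 5–14); steps 3 and 4 make the side fragment 9.

**Steps most likely to fail**

Step 10 (proposed new method). The risk is loss of regiocontrol: silylation at the hindered enol oxygen, or silyl exchange during the methylation, would place the enol ether at C1 instead of C5. The fallback uses known chemistry and sets out from 16. Direct O-methylation of the dione with Me3SiCHN2 in toluene/MeOH is not selective and should give 18 together with its regioisomer (6R)-6-[(2S)-1-(3,4-dimethoxyphenyl)propan-2-yl]-3,6-dimethoxycyclohex-2-en-1-one F1. The two are separated by chromatography, F1 is hydrolysed back to 16 with 1 M HCl in THF and recycled, and the route is rejoined at 18.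

Step 7 (key step). The α-branched ketone is a demanding acceptor, so addition of the enaminol may be slow. Base-mediated enolisation could then compete (epimerisation at C8, β-elimination that opens the dioxolane, aldol closure), or facial selectivity at C4 could be insufficient. The fallback sets out from 13 and forms the same C4–C5 bond without base: reductive ketyl–carbonyl (pinacol) cyclisation with SmI2 (divalent samarium) in THF/t-BuOH at −78 °C. After chromatographic separation of the C4 epimers this should give the cis-diol (8R)-8-[(2S)-1-(3,4-dimethoxyphenyl)propan-2-yl]-1,4-dioxaspiro[4.5]decane-7,8-diol F2. Oxidation of the secondary hydroxyl alone (SO3·pyridine, DMSO, i-Pr2NEt) returns to the route at 14.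

Step 8. Alkylation of the hindered, hydrogen-bonded tertiary α-ketol may be sluggish, and methylation at a ketal oxygen with ketal cleavage may compete. The fallback sets out from 14 and uses NaH and MeI in THF/DMF at 0 °C. The tertiary alkoxide is methylated, and enolisation toward C6 is allowed to open the dioxolane by β-elimination, the freed primary alkoxide being methylated as well. This should give the vinylogous ester (6R)-6-[(2S)-1-(3,4-dimethoxyphenyl)propan-2-yl]-6-methoxy-3-(2-methoxyethoxy)cyclohex-2-en-1-one F3. Hydrolysis of F3 with 1 M HCl in THF gives the dione, so the route is rejoined at 16 and step 9 is bypassed.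

**Further compounds**
F1 | step 10 | (6R)-6-[(2S)-1-(3,4-dimethoxyphenyl)propan-2-yl]-3,6-dimethoxycyclohex-2-en-1-one | C1C[C@@](OC)([C@@H](C)Cc2ccc(OC)c(OC)c2)C(=O)C=C1OC
F2 | step 7 | (8R)-8-[(2S)-1-(3,4-dimethoxyphenyl)propan-2-yl]-1,4-dioxaspiro[4.5]decane-7,8-diol (cis) | C1C[C@@](O)([C@@H](C)Cc2ccc(OC)c(OC)c2)C(O)CC13OCCO3
F3 | step 8 | (6R)-6-[(2S)-1-(3,4-dimethoxyphenyl)propan-2-yl]-6-methoxy-3-(2-methoxyethoxy)cyclohex-2-en-1-one | C1C[C@@](OC)([C@@H](C)Cc2ccc(OC)c(OC)c2)C(=O)C=C1OCCOC
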